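**Assumption (one line):** (E)-citral is used, the MBH carbonate is racemic because its stereocentre is destroyed in the SN2′/SN2′ allylation, and acetylation is selective for the primary alcohol.

## Retrosynthetic overview
1. The target comes from a primary-OH acetylation and an allylic-alcohol to Z-enal oxidation on a nine-membered Z-enoate. That ring is formed last, by ring-closing metathesis (RCM) of an acyclic diene.
2. The diene carries the pre-formed E-trisubstituted alkene. It comes from Zr-catalysed methylalumination of a homopropargylic alcohol, followed by Cu-catalysed allylation.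
3. The homopropargylic alcohol comes from a catalyst-controlled allenylboration of a three-stereocentre aldehyde.
4. That aldehyde comes from one-pot organocatalytic reductive allylation of achiral citral with a Morita–Baylis–Hillman (MBH) carbonate made from methyl acrylate and TBSOCH2CHO.

## Route

**Step 1**
Reactants: 1 methyl acrylate; 2 2-(tert-butyldimethylsilyloxy)acetaldehyde
Product: 3 methyl 2-[1-hydroxy-2-(TBSO)ethyl]acrylate (racemic)
Conditions: DABCO (20 mol%), neat, rt, 4 d
Reagents that add atoms: none
Why: Morita–Baylis–Hillman reaction; the carbinol stereocentre is irrelevant because it is destroyed in Step 3.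

**Step 2**
Reactants: 3; 4 di-tert-butyl dicarbonate
Product: 5 MBH tert-butyl carbonate
Conditions: 4, DMAP (5 mol%), CH2Cl2, 0 °C to rt
Reagents that add atoms: Boc2O (4), CC(C)(C)OC(=O)OC(=O)OC(C)(C)C
Why: O-acylation gives an allylic carbonate that can act as a leaving-group electrophile in Lewis-base catalysis.

**Step 3**
Reactants: 6 (E)-citral; 7 Hantzsch ester; 5
Product: 8, OHC–CH(i)[(S)-CH(Me)CH2CH2CH=CMe2]–CH(a)(CH2OTBS)–C(=CH2)CO2Me, with i = R, a = R and the side-chain carbon = S
Conditions: chiral imidazolidinone·TCA (20 mol%), PPh3 (20 mol%), 7 (1.3 equiv), 5 (1.5 equiv), Et2O, –20 °C to rt, 48 h; aqueous work-up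
Reagents that add atoms: none (Hantzsch ester leaves only H; catalysts are not incorporated)
Why: Proposed new method: a one-pot organocatalytic reductive α-allylation.
- The iminium of citral accepts hydride from 7 at the β-carbon, which sets the (S)-citronellyl stereocentre.
- The resulting (E)-enamine is intercepted by the allylphosphonium from PPh3 and 5 (SN2′ then SN2′), forming the i–a bond and setting i and a.
- The closest known reactions are amine-catalysed transfer hydrogenation of β,β-disubstituted enals, and phosphine-catalysed allylic substitution of MBH carbonates. Their combination in one pot, with a protonation-prone enamine, has not been shown.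

**Step 4**
Reactants: 8; 9 allenylboronic acid pinacol ester
Product: 10 homopropargylic alcohol, with h = S
Conditions: 9 (1.5 equiv), chiral phosphoric acid (TRIP, 10 mol%), toluene, –40 °C
Reagents that add atoms: allenyl-Bpin (9), C=C=CB1OC(C)(C)C(C)(C)O1, which delivers the propargyl group
Why: Catalytic asymmetric allenylboration of an α-branched aldehyde through a chair-like closed transition state; catalyst control overrides the substrate's Felkin bias and sets the carbinol stereocentre.

**Step 5**
Reactants: 10; 11 trimethylaluminium; 12 allyl bromide
Product: 13, the diene with the E-trisubstituted alkene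
Conditions: Me3Al (3 equiv), Cp2ZrCl2 (20 mol%), CH2Cl2, 0 °C to rt; then CuCl (20 mol%), allyl bromide (3 equiv), THF, –30 °C to rt
Reagents that add atoms: AlMe3 (11), C[Al](C)C; allyl bromide (12), C=CCBr
Why: Negishi syn-methylalumination of the terminal alkyne puts Me on the internal carbon and Al on the terminal carbon. Cu-catalysed SN2 allylation then replaces Al with retention, so the allyl group ends up trans to the CH2CH(OH) arm, which is the required ring-E geometry.

**Step 6**
Reactants: 13
Product: 14, the nine-membered Z-enoate, plus ethylene
Conditions: Hoveyda–Grubbs II (10 mol%), toluene, 0.002 M, 80 °C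
Reagents that add atoms: none
Why: Ring-closing metathesis joins the α-substituted acrylate and the terminal vinyl group, forming the trisubstituted b=c alkene; it is necessarily ring-cis (Z), and all stereocentres are untouched.

**Step 7**
Reactants: 14
Product: 15, the allylic alcohol
Conditions: DIBAL-H (3 equiv), toluene, –78 to 0 °C
Reagents that add atoms: none
Why: DIBAL reduces the α,β-unsaturated ester to the allylic alcohol; the TBS ether and alkenes survive.

**Step 8**
Reactants: 15
Product: 16, the Z-enal TBS ether
Conditions: activated MnO2 (15 equiv), CH2Cl2, rt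
Reagents that add atoms: none
Why: MnO2 oxidises only the allylic primary alcohol; the non-allylic secondary alcohol is untouched.

**Step 9**
Reactants: 16
Product: 17, the hydroxy-enal
Conditions: HF·pyridine, pyridine, THF, 0 °C
Reagents that add atoms: none
Why: Buffered fluoride removes the primary TBS ether without touching the enal.

**Step 10**
Reactants: 17; 18 acetic anhydride
Product: 19, hydroxyacetyldictyolal
Conditions: 18 (1.05 equiv), pyridine, CH2Cl2, –20 °C
Reagents that add atoms: Ac2O (18), CC(=O)OC(C)=O
Why: Chemoselective acetylation of the unhindered primary alcohol over the hindered secondary alcohol; no stereocentre is affected.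

## Compound list
1 | methyl acrylate | C=CC(=O)OC | starting material
2 | 2-(TBSO)acetaldehyde | O=CCO[Si](C)(C)C(C)(C)C | starting material
3 | MBH adduct | C=C(C(=O)OC)C(O)CO[Si](C)(C)C(C)(C)C | intermediate
4 | di-tert-butyl dicarbonate | CC(C)(C)OC(=O)OC(=O)OC(C)(C)C | starting material
5 | MBH Boc-carbonate | C=C(C(=O)OC)C(OC(=O)OC(C)(C)C)CO[Si](C)(C)C(C)(C)C | intermediate
6 | (E)-citral | CC(C)=CCC/C(C)=C/C=O | starting material
7 | Hantzsch ester | CCOC(=O)C1=C(C)NC(C)=C(C1)C(=O)OCC | starting material
8 | three-stereocentre aldehyde | O=C[C@H]([C@@H](C)CCC=C(C)C)[C@@H](CO[Si](C)(C)C(C)(C)C)C(=C)C(=O)OC | intermediate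
9 | allenyl-Bpin | C=C=CB1OC(C)(C)C(C)(C)O1 | starting material
10 | homopropargylic alcohol | C#CC[C@H](O)[C@H]([C@@H](C)CCC=C(C)C)[C@@H](CO[Si](C)(C)C(C)(C)C)C(=C)C(=O)OC | intermediate
11 | trimethylaluminium | C[Al](C)C | starting material
12 | allyl bromide | C=CCBr | starting material
13 | RCM precursor | C=CC/C=C(\C)C[C@H](O)[C@H]([C@@H](C)CCC=C(C)C)[C@@H](CO[Si](C)(C)C(C)(C)C)C(=C)C(=O)OC | intermediate
14 | nine-membered enoate | CC(C)(C)[Si](C)(C)OC[C@H]1/C(C(=O)OC)=C\C/C=C(\C)C[C@H](O)[C@@H]1[C@@H](C)CCC=C(C)C | intermediate
15 | allylic alcohol | CC(C)(C)[Si](C)(C)OC[C@H]1/C(CO)=C\C/C=C(\C)C[C@H](O)[C@@H]1[C@@H](C)CCC=C(C)C | intermediate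
16 | Z-enal TBS ether | CC(C)(C)[Si](C)(C)OC[C@H]1/C(C=O)=C\C/C=C(\C)C[C@H](O)[C@@H]1[C@@H](C)CCC=C(C)C | intermediate
17 | hydroxy-enal | OC[C@H]1/C(C=O)=C\C/C=C(\C)C[C@H](O)[C@@H]1[C@@H](C)CCC=C(C)C | intermediate
18 | acetic anhydride | CC(=O)OC(C)=O | starting material
19 | hydroxyacetyldictyolal | CC(=O)OC[C@H]1/C(C=O)=C\C/C=C(\C)C[C@H](O)[C@@H]1[C@@H](C)CCC=C(C)C | target

## Totals
Total steps: 10. Longest linear sequence: 10 from methyl acrylate (8 from citral).

## Three steps most likely to fail
1. **Step 3 (proposed new cascade).**
   - Risks: the enamine is protonated to citronellal before it is allylated, Hantzsch ester reduces the MBH carbonate or acrylate, and the diastereoselectivity at i and a is only moderate.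
   - Fallback (known chemistry): do two steps. First, amine-catalysed transfer hydrogenation of 6 gives (S)-citronellal. Second, enamine/Pd cooperative α-allylation of that aldehyde with carbonate 5 gives 8.
2. **Step 6 (RCM to the nine-membered ring).**
   - Risks: oligomerisation, or failure to close the (E,Z)-nine-membered ring from a hindered 1,1-disubstituted acrylate.
   - Fallback: tether-directed RCM. Bridge the h-OH and the primary OH with a di-tert-butylsilylene, which requires TBS removal and re-protection. Close the ring within the preorganised siloxane-bridged bicycle, then remove the silylene.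
3. **Step 5 (methylalumination and Cu-allylation).**
   - Risks: the free alcohol and the acrylate interfere, and conjugate addition competes.
   - Fallback: hydrate the terminal alkyne with Au(I) to the β-hydroxy methyl ketone. Then build the trisubstituted alkene by Julia–Kocienski olefination with a but-3-enyl tetrazolyl sulfone, with E/Z separation.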